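**Retrosynthetic overview**

- Gnetumontanin B comes from its nonamethyl ether by global O‑demethylation; all four stereocentres are set before that.
- The strategy rests on ring A (the styryl‑bearing dihydrobenzofuran): O1, C7a, C3a and C3 are a latent ortho‑quinone methide heterodiene, and C2 is the benzylic carbon on C7 of ring M, used as a one‑carbon sulfonium ylide. The key disconnection is therefore C2–C3 plus O1–C2, a convergent [4+1] union of two fragments.
- Ring M is made first by the same [4+1] from a bromophenol sulfone and a 2,4‑dimethoxybenzyl ylide. The bromine ends up at C7 and is the handle for the benzylic carbon (Br → CHO → CH2OH → sulfonium); late electrophilic formylation would not discriminate among the activated arenes.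
- Both quinone methide precursors come from a salicylaldehyde, one stock solution of 3,5‑dimethoxyphenylmagnesium bromide and p‑toluenesulfinic acid; the stilbene is installed by a Heck reaction before the Grignard addition.
- Order of ring formation: the chiral thiolane (reagent, step 2), the ring M dihydrofuran (step 8), the ring A dihydrofuran (step 16).

Key step: step 16

Assumption: the sense of induction of (2S,5S)‑2,5‑dimethylthiolane is taken by analogy with benzylidene transfer from this class of sulfide to aldehydes; if the annulations show the opposite sense, the (2R,5R)‑sulfide from (2S,5S)‑hexane‑2,5‑diol is used with no other change.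

**Route**

Step 1
Reactants: 1 (2R,5R)-hexane-2,5-diol
Product: 2 (2R,5R)-hexane-2,5-diyl dimethanesulfonate
Conditions: MsCl, Et3N, CH2Cl2, 0 °C
Reagents that add atoms: methanesulfonyl chloride, CS(=O)(=O)Cl
Why: O‑sulfonylation of the two secondary alcohols forms only O–S bonds, so both stereocentres are retained.

Step 2
Reactants: 2 (2R,5R)-hexane-2,5-diyl dimethanesulfonate
Product: 3 (2S,5S)-2,5-dimethylthiolane
Conditions: Na2S·9H2O, DMSO, rt; distillation
Reagents that add atoms: sodium sulfide, [Na+].[Na+].[S-2]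
Why: Double SN2 displacement by sulfide (the second one a 5‑exo‑tet closure) inverts both carbons, so the (2R,5R) dimesylate should give the C2‑symmetric trans (2S,5S) thiolane.

Step 3
Reactants: 4 2,4-dimethoxybenzyl alcohol; 3 (2S,5S)-2,5-dimethylthiolane
Product: 5 (2S,5S)-1-(2,4-dimethoxybenzyl)-2,5-dimethylthiolan-1-ium tetrafluoroborate
Conditions: 3 (1.5 equiv), HBF4·OEt2, CH2Cl2, 0 °C; precipitation with Et2O
Reagents that add atoms: tetrafluoroboric acid (as its diethyl ether complex), [H+].F[B-](F)(F)F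
Why: Acid‑mediated SN1 S‑alkylation, in which the 2,4‑dimethoxybenzyl cation is trapped by the soft sulfide and kept as the salt of a non‑nucleophilic anion; sulfur is not stereogenic because the sulfide is C2‑symmetric.

Step 4
Reactants: 6 2-bromo-5-methoxyphenol
Product: 7 3-bromo-2-hydroxy-6-methoxybenzaldehyde
Conditions: MgCl2, Et3N, (CH2O)n, THF, reflux; then 1 M HCl
Reagents that add atoms: paraformaldehyde (as formaldehyde), C=O
Why: Magnesium‑mediated ortho‑formylation of a phenol (Casnati–Skattebøl reaction) delivers formaldehyde only ortho to the phenoxide, and the single free ortho position is the one between OH and OMe because the other carries bromine.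

Step 5
Reactants: 8 1-bromo-3,5-dimethoxybenzene
Product: 9 3,5-dimethoxyphenylmagnesium bromide (stock solution in THF, titrated and kept under argon for steps 6 and 14)
Conditions: Mg turnings, I2 (cat.), THF, 50 °C
Reagents that add atoms: magnesium, [Mg]
Why: Grignard formation by insertion of magnesium into the aryl C–Br bond, which the two meta methoxy groups do not disturb, gives one batch of reagent that serves both carbinol syntheses.

Step 6
Reactants: 7 3-bromo-2-hydroxy-6-methoxybenzaldehyde; 9 3,5-dimethoxyphenylmagnesium bromide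
Product: 10 racemic 2-bromo-6-[(3,5-dimethoxyphenyl)(hydroxy)methyl]-5-methoxyphenol
Conditions: 9 (2.5 equiv, THF solution), THF, 0 °C to rt; H2O
Reagents that add atoms: none
Why: Grignard addition to the aldehyde after the first equivalent has deprotonated the phenol; the aryl bromide of 7 is inert to an arylmagnesium halide without a catalyst, and the carbinol may be racemic because this centre is lost later.

Step 7
Reactants: 10 racemic 2-bromo-6-[(3,5-dimethoxyphenyl)(hydroxy)methyl]-5-methoxyphenol
Product: 11 racemic 6-bromo-2-[(3,5-dimethoxyphenyl)(4-methylbenzenesulfonyl)methyl]-3-methoxyphenol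
Conditions: p-TolSO2H, CH2Cl2, rt
Reagents that add atoms: p-toluenesulfinic acid, Cc1ccc(S(=O)O)cc1
Why: SN1 sulfinate exchange: the sulfinic acid ionises the diaryl carbinol, which is flanked by OH and OMe, and S‑alkylation of the sulfinate gives the crystalline sulfone that is the standard base‑labile quinone methide precursor.

Step 8
Reactants: 11 racemic 6-bromo-2-[(3,5-dimethoxyphenyl)(4-methylbenzenesulfonyl)methyl]-3-methoxyphenol; 5 (2S,5S)-1-(2,4-dimethoxybenzyl)-2,5-dimethylthiolan-1-ium tetrafluoroborate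
Product: 15 (2S,3S)-7-bromo-2-(2,4-dimethoxyphenyl)-3-(3,5-dimethoxyphenyl)-4-methoxy-2,3-dihydro-1-benzofuran, via ortho-quinone methide 12 (not isolated), via sulfonium ylide 13 (not isolated), via anti betaine 14 (not isolated)
Conditions: Cs2CO3 (3 equiv), CH2Cl2, −20 °C to rt
Reagents that add atoms: none
Why: Proposed new method: Cs2CO3 turns 11 into ortho‑quinone methide 12 by loss of sulfinate and 5 into benzylic ylide 13, whose carbon adds to the methide carbon with rearomatisation to give betaine 14, and the phenoxide then closes the dihydrofuran by 5‑exo‑tet SN2 displacement of the thiolane with inversion, so that the anti betaine gives the trans ring; the closest known reaction type is the base‑mediated [4+1] annulation of ortho‑quinone methides from 2‑(tosylmethyl)phenols with sulfur ylides, and the new element is that C2 and C3 are set as (2S,3S) by the C2‑symmetric (2S,5S)‑thiolane, which shields one face of the ylide carbon as it does in benzylidene transfer from sulfonium ylides to aldehydes.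

Step 9
Reactants: 15 (2S,3S)-7-bromo-2-(2,4-dimethoxyphenyl)-3-(3,5-dimethoxyphenyl)-4-methoxy-2,3-dihydro-1-benzofuran
Product: 17 (2S,3S)-2-(2,4-dimethoxyphenyl)-3-(3,5-dimethoxyphenyl)-4-methoxy-2,3-dihydro-1-benzofuran-7-carbaldehyde, via aryllithium 16 (not isolated)
Conditions: n-BuLi (1.1 equiv), THF, −78 °C; DMF, −78 to 0 °C; H2O
Reagents that add atoms: N,N-dimethylformamide, CN(C)C=O
Why: Bromine–lithium exchange at −78 °C is faster than any deprotonation, so the formyl group (Bouveault formylation) enters only at C7, a position no electrophilic formylation could single out; the C2 and C3 centres are not touched.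

Step 10
Reactants: 17 (2S,3S)-2-(2,4-dimethoxyphenyl)-3-(3,5-dimethoxyphenyl)-4-methoxy-2,3-dihydro-1-benzofuran-7-carbaldehyde
Product: 18 [(2S,3S)-2-(2,4-dimethoxyphenyl)-3-(3,5-dimethoxyphenyl)-4-methoxy-2,3-dihydro-1-benzofuran-7-yl]methanol
Conditions: NaBH4, MeOH/THF, 0 °C
Reagents that add atoms: none
Why: Borohydride reduction of an aryl aldehyde to the benzylic alcohol, with nothing else in the molecule reducible.

Step 11
Reactants: 18 [(2S,3S)-2-(2,4-dimethoxyphenyl)-3-(3,5-dimethoxyphenyl)-4-methoxy-2,3-dihydro-1-benzofuran-7-yl]methanol; 3 (2S,5S)-2,5-dimethylthiolane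
Product: 19 (2S,5S)-1-{[(2S,3S)-2-(2,4-dimethoxyphenyl)-3-(3,5-dimethoxyphenyl)-4-methoxy-2,3-dihydro-1-benzofuran-7-yl]methyl}-2,5-dimethylthiolan-1-ium tetrafluoroborate
Conditions: 3 (3 equiv), HBF4·OEt2 (1.05 equiv), CH2Cl2, −40 to 0 °C; precipitation with Et2O
Reagents that add atoms: tetrafluoroboric acid (as its diethyl ether complex), [H+].F[B-](F)(F)F
Why: The same acid‑mediated SN1 S‑alkylation as in step 3: the C7 benzylic alcohol, ortho to O1 and para to the C4 methoxy group, ionises far more readily than the ring C2–O bond, and excess sulfide outcompetes the dimethoxyphenyl rings for the cation.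

Step 12
Reactants: 20 4-bromo-2,6-dimethoxybenzaldehyde
Product: 21 4-bromo-2-hydroxy-6-methoxybenzaldehyde
Conditions: BCl3 (1.1 equiv), CH2Cl2, −78 to 0 °C; H2O
Reagents that add atoms: none
Why: Chelation‑directed mono‑demethylation: BCl3 bound to the formyl oxygen cleaves one flanking methyl ether through a six‑membered boron chelate, which then blocks cleavage of the second.

Step 13
Reactants: 21 4-bromo-2-hydroxy-6-methoxybenzaldehyde; 22 4-methoxystyrene
Product: 23 2-hydroxy-6-methoxy-4-[(E)-2-(4-methoxyphenyl)ethenyl]benzaldehyde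
Conditions: Pd(OAc)2 (5 mol %), P(o-tol)3 (10 mol %), Et3N, DMF, 100 °C
Reagents that add atoms: none
Why: Mizoroki–Heck reaction: oxidative addition into the bromide para to the formyl group, insertion of the styrene at its terminal carbon and syn β‑hydride elimination should give the E‑stilbene, with the phenol tolerated as its ammonium salt.

Step 14
Reactants: 23 2-hydroxy-6-methoxy-4-[(E)-2-(4-methoxyphenyl)ethenyl]benzaldehyde; 9 3,5-dimethoxyphenylmagnesium bromide
Product: 24 racemic 2-[(3,5-dimethoxyphenyl)(hydroxy)methyl]-3-methoxy-5-[(E)-2-(4-methoxyphenyl)ethenyl]phenol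
Conditions: 9 (2.5 equiv, THF solution), THF, 0 °C to rt; H2O
Reagents that add atoms: none
Why: Grignard 1,2‑addition to the aldehyde of the magnesium phenoxide; the acid‑labile carbinol is taken on crude and may be racemic because its centre is lost in step 16.

Step 15
Reactants: 24 racemic 2-[(3,5-dimethoxyphenyl)(hydroxy)methyl]-3-methoxy-5-[(E)-2-(4-methoxyphenyl)ethenyl]phenol
Product: 25 racemic 2-[(3,5-dimethoxyphenyl)(4-methylbenzenesulfonyl)methyl]-3-methoxy-5-[(E)-2-(4-methoxyphenyl)ethenyl]phenol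
Conditions: p-TolSO2H, CH2Cl2, rt
Reagents that add atoms: p-toluenesulfinic acid, Cc1ccc(S(=O)O)cc1
Why: SN1 sulfinate exchange as in step 7; sulfinate capture is reversible under the acid, so the delocalised cation should end at the benzylic carbon, the only position that keeps both the arene and the stilbene intact.

Step 16
Reactants: 25 racemic 2-[(3,5-dimethoxyphenyl)(4-methylbenzenesulfonyl)methyl]-3-methoxy-5-[(E)-2-(4-methoxyphenyl)ethenyl]phenol; 19 (2S,5S)-1-{[(2S,3S)-2-(2,4-dimethoxyphenyl)-3-(3,5-dimethoxyphenyl)-4-methoxy-2,3-dihydro-1-benzofuran-7-yl]methyl}-2,5-dimethylthiolan-1-ium tetrafluoroborate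
Product: 29 (2S,3S)-2-[(2S,3S)-2-(2,4-dimethoxyphenyl)-3-(3,5-dimethoxyphenyl)-4-methoxy-2,3-dihydro-1-benzofuran-7-yl]-3-(3,5-dimethoxyphenyl)-4-methoxy-6-[(E)-2-(4-methoxyphenyl)ethenyl]-2,3-dihydro-1-benzofuran (gnetumontanin B nonamethyl ether), via ortho-quinone methide 26 (not isolated), via sulfonium ylide 27 (not isolated), via anti betaine 28 (not isolated)
Conditions: 25 (1.3 equiv), 19 (1 equiv), Cs2CO3 (3 equiv), CH2Cl2, −20 °C to rt
Reagents that add atoms: none
Why: Proposed new method: Cs2CO3 deprotonates the phenol of 25, which expels p‑toluenesulfinate to give ortho‑quinone methide 26, and deprotonates the benzylic CH2 of 19 to give ylide 27; the ylide carbon adds to the exocyclic methide carbon (C2–C3 bond, ring A rearomatises) to give betaine 28, and the phenoxide then displaces the thiolane at C2 with inversion (O1–C2 bond). The closest known reaction type is the base‑mediated [4+1] annulation of ortho‑quinone methides from 2‑(tosylmethyl)phenols with sulfur ylides, which gives trans‑2,3‑dihydrobenzofurans; new here is a benzylic ylide carried on a chiral thiolane as the source of absolute configuration, a role this sulfide class plays in benzylidene transfer to aldehydes. The ring A dihydrofuran closes by 5‑exo‑tet SN2 substitution. C3 is set in the C–C bond‑forming step by the ylide face left open by the C2‑symmetric (2S,5S)‑thiolane together with the anti approach of the methide, and C2 follows from inversion in the anti betaine, so that the two aryl groups end up trans, (2S,3S). The step needs attack at the methide carbon and not at the styryl terminus, which is secured because only addition at the methide carbon restores the aromatic ring; it also needs C‑alkylation of the ylide to outrun benzyl transfer from the sulfonium salt to phenoxide or sulfinate, which the ready sulfinate loss from the doubly oxygen‑flanked, styryl‑conjugated benzylic position and the low temperature in a non‑polar solvent should favour. The ring M stereocentres are remote from the reacting carbon and are expected to act as spectators.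

Step 17
Reactants: 29 gnetumontanin B nonamethyl ether
Product: 30 gnetumontanin B
Conditions: BBr3 (15 equiv), CH2Cl2, −78 to 0 °C; H2O
Reagents that add atoms: none
Why: Lewis‑acid cleavage of the nine aryl methyl ethers with BBr3, a demethylation used on permethylated stilbene oligomers that contain dihydrobenzofurans; no stereocentre is touched, and a reversible opening of a C2–O bond would re‑close to the favoured trans ring.

**Compound list**

1 | (2R,5R)-hexane-2,5-diol | C[C@@H](O)CC[C@@H](C)O | starting material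
2 | (2R,5R)-hexane-2,5-diyl dimethanesulfonate | C[C@@H](OS(C)(=O)=O)CC[C@@H](C)OS(C)(=O)=O | intermediate
3 | (2S,5S)-2,5-dimethylthiolane | C[C@H]1CC[C@H](C)S1 | intermediate
4 | 2,4-dimethoxybenzyl alcohol | COc1ccc(CO)c(OC)c1 | starting material
5 | (2S,5S)-1-(2,4-dimethoxybenzyl)-2,5-dimethylthiolan-1-ium tetrafluoroborate | C[C@H]1CC[C@H](C)[S+]1Cc1ccc(OC)cc1OC.F[B-](F)(F)F | intermediate
6 | 2-bromo-5-methoxyphenol | COc1ccc(Br)c(O)c1 | starting material
7 | 3-bromo-2-hydroxy-6-methoxybenzaldehyde | COc1ccc(Br)c(O)c1C=O | intermediate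
8 | 1-bromo-3,5-dimethoxybenzene | COc1cc(Br)cc(OC)c1 | starting material
9 | 3,5-dimethoxyphenylmagnesium bromide | COc1cc([Mg]Br)cc(OC)c1 | intermediate
10 | racemic 2-bromo-6-[(3,5-dimethoxyphenyl)(hydroxy)methyl]-5-methoxyphenol | COc1cc(OC)cc(C(O)c2c(O)c(Br)ccc2OC)c1 | intermediate
11 | racemic 6-bromo-2-[(3,5-dimethoxyphenyl)(4-methylbenzenesulfonyl)methyl]-3-methoxyphenol | COc1cc(OC)cc(C(c2c(O)c(Br)ccc2OC)S(=O)(=O)c2ccc(C)cc2)c1 | intermediate
12 | 2-bromo-6-[(3,5-dimethoxyphenyl)methylidene]-5-methoxycyclohexa-2,4-dien-1-one (ring M ortho-quinone methide) | O=C1C(Br)=CC=C(OC)C1=Cc1cc(OC)cc(OC)c1 | intermediate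
13 | (2,4-dimethoxyphenyl)[(2S,5S)-2,5-dimethylthiolan-1-ium-1-yl]methanide (ylide of 5) | C[C@H]1CC[C@H](C)[S+]1[CH-]c1ccc(OC)cc1OC | intermediate
14 | 6-bromo-2-[(1S,2R)-1-(3,5-dimethoxyphenyl)-2-(2,4-dimethoxyphenyl)-2-[(2S,5S)-2,5-dimethylthiolan-1-ium-1-yl]ethyl]-3-methoxyphenolate (anti betaine) | C[C@H]1CC[C@H](C)[S+]1[C@@H](c1ccc(OC)cc1OC)[C@@H](c1cc(OC)cc(OC)c1)c1c(OC)ccc(Br)c1[O-] | intermediate
15 | (2S,3S)-7-bromo-2-(2,4-dimethoxyphenyl)-3-(3,5-dimethoxyphenyl)-4-methoxy-2,3-dihydro-1-benzofuran | Brc1ccc(OC)c2c1O[C@H](c1ccc(OC)cc1OC)[C@H]2c1cc(OC)cc(OC)c1 | intermediate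
16 | (2S,3S)-2-(2,4-dimethoxyphenyl)-3-(3,5-dimethoxyphenyl)-4-methoxy-2,3-dihydro-1-benzofuran-7-yllithium | [Li]c1ccc(OC)c2c1O[C@H](c1ccc(OC)cc1OC)[C@H]2c1cc(OC)cc(OC)c1 | intermediate
17 | (2S,3S)-2-(2,4-dimethoxyphenyl)-3-(3,5-dimethoxyphenyl)-4-methoxy-2,3-dihydro-1-benzofuran-7-carbaldehyde | O=Cc1ccc(OC)c2c1O[C@H](c1ccc(OC)cc1OC)[C@H]2c1cc(OC)cc(OC)c1 | intermediate
18 | [(2S,3S)-2-(2,4-dimethoxyphenyl)-3-(3,5-dimethoxyphenyl)-4-methoxy-2,3-dihydro-1-benzofuran-7-yl]methanol | OCc1ccc(OC)c2c1O[C@H](c1ccc(OC)cc1OC)[C@H]2c1cc(OC)cc(OC)c1 | intermediate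
19 | (2S,5S)-1-{[(2S,3S)-2-(2,4-dimethoxyphenyl)-3-(3,5-dimethoxyphenyl)-4-methoxy-2,3-dihydro-1-benzofuran-7-yl]methyl}-2,5-dimethylthiolan-1-ium tetrafluoroborate | C[C@H]1CC[C@H](C)[S+]1Cc1ccc(OC)c2c1O[C@H](c1ccc(OC)cc1OC)[C@H]2c1cc(OC)cc(OC)c1.F[B-](F)(F)F | intermediate
20 | 4-bromo-2,6-dimethoxybenzaldehyde | COc1cc(Br)cc(OC)c1C=O | starting material
21 | 4-bromo-2-hydroxy-6-methoxybenzaldehyde | COc1cc(Br)cc(O)c1C=O | intermediate
22 | 4-methoxystyrene | COc1ccc(C=C)cc1 | starting material
23 | 2-hydroxy-6-methoxy-4-[(E)-2-(4-methoxyphenyl)ethenyl]benzaldehyde | COc1ccc(/C=C/c2cc(O)c(C=O)c(OC)c2)cc1 | intermediate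
24 | racemic 2-[(3,5-dimethoxyphenyl)(hydroxy)methyl]-3-methoxy-5-[(E)-2-(4-methoxyphenyl)ethenyl]phenol | COc1ccc(/C=C/c2cc(O)c(C(O)c3cc(OC)cc(OC)c3)c(OC)c2)cc1 | intermediate
25 | racemic 2-[(3,5-dimethoxyphenyl)(4-methylbenzenesulfonyl)methyl]-3-methoxy-5-[(E)-2-(4-methoxyphenyl)ethenyl]phenol | COc1ccc(/C=C/c2cc(O)c(C(c3cc(OC)cc(OC)c3)S(=O)(=O)c3ccc(C)cc3)c(OC)c2)cc1 | intermediate
26 | 6-[(3,5-dimethoxyphenyl)methylidene]-5-methoxy-3-[(E)-2-(4-methoxyphenyl)ethenyl]cyclohexa-2,4-dien-1-one (ring A ortho-quinone methide) | O=C1C=C(/C=C/c2ccc(OC)cc2)C=C(OC)C1=Cc1cc(OC)cc(OC)c1 | intermediate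
27 | [(2S,3S)-2-(2,4-dimethoxyphenyl)-3-(3,5-dimethoxyphenyl)-4-methoxy-2,3-dihydro-1-benzofuran-7-yl][(2S,5S)-2,5-dimethylthiolan-1-ium-1-yl]methanide (ylide of 19) | C[C@H]1CC[C@H](C)[S+]1[CH-]c1ccc(OC)c2c1O[C@H](c1ccc(OC)cc1OC)[C@H]2c1cc(OC)cc(OC)c1 | intermediate
28 | 2-[(1S,2R)-2-[(2S,3S)-2-(2,4-dimethoxyphenyl)-3-(3,5-dimethoxyphenyl)-4-methoxy-2,3-dihydro-1-benzofuran-7-yl]-1-(3,5-dimethoxyphenyl)-2-[(2S,5S)-2,5-dimethylthiolan-1-ium-1-yl]ethyl]-3-methoxy-5-[(E)-2-(4-methoxyphenyl)ethenyl]phenolate (anti betaine) | C[C@H]1CC[C@H](C)[S+]1[C@@H](c1ccc(OC)c2c1O[C@H](c1ccc(OC)cc1OC)[C@H]2c1cc(OC)cc(OC)c1)[C@@H](c1cc(OC)cc(OC)c1)c1c(OC)cc(/C=C/c2ccc(OC)cc2)cc1[O-] | intermediate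
29 | gnetumontanin B nonamethyl ether, (2S,3S)-2-[(2S,3S)-2-(2,4-dimethoxyphenyl)-3-(3,5-dimethoxyphenyl)-4-methoxy-2,3-dihydro-1-benzofuran-7-yl]-3-(3,5-dimethoxyphenyl)-4-methoxy-6-[(E)-2-(4-methoxyphenyl)ethenyl]-2,3-dihydro-1-benzofuran | COc1ccc(/C=C/c2cc(OC)c3c(c2)O[C@H](c2ccc(OC)c4c2O[C@H](c2ccc(OC)cc2OC)[C@H]4c2cc(OC)cc(OC)c2)[C@H]3c2cc(OC)cc(OC)c2)cc1 | intermediate
30 | gnetumontanin B | Oc1ccc(/C=C/c2cc(O)c3c(c2)O[C@H](c2ccc(O)c4c2O[C@H](c2ccc(O)cc2O)[C@H]4c2cc(O)cc(O)c2)[C@H]3c2cc(O)cc(O)c2)cc1 | target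

**Step count and risk**

Total step count: 17. Longest linear sequence: 9 steps (steps 4, 6, 7, 8, 9, 10, 11, 16, 17).

Steps most likely to fail:

1. Step 16 (key step). What may go wrong is benzyl transfer from the electron‑rich sulfonium salt to phenoxide or sulfinate in place of C‑alkylation of the ylide, or weak facial control by the thiolane so that the ring A centres form in both senses. The fallback keeps the [4+1] union but moves the stereocontrol from the reagent to a separation, and uses the known achiral version of the annulation. It sets out from 18: treatment with tetrahydrothiophene and HBF4·OEt2 in CH2Cl2 should give 1-{[(2S,3S)-2-(2,4-dimethoxyphenyl)-3-(3,5-dimethoxyphenyl)-4-methoxy-2,3-dihydro-1-benzofuran-7-yl]methyl}thiolan-1-ium tetrafluoroborate F1. With 25 and Cs2CO3 in CH2Cl2 this salt forms its ylide F2, which adds to 26 on either face to give the anti betaine with the (1S,2R) ethyl centres F3 and the anti betaine with the (1R,2S) ethyl centres F4. Ring closure then gives 29 together with its ring A (2R,3R) diastereomer F5, both with trans rings. Because ring M is already enantiopure these are diastereomers and are separated by preparative HPLC, and the route is rejoined at 29.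

2. Step 8. What may go wrong is low enantioselectivity with the very electron‑rich 2,4‑dimethoxybenzyl ylide, or SN1 loss of the benzyl group from the salt before the ylide forms. The fallback uses the known achiral annulation and a resolution. It sets out from 4: tetrahydrothiophene and HBF4·OEt2 should give 1-(2,4-dimethoxybenzyl)thiolan-1-ium tetrafluoroborate F6. With 11 and Cs2CO3 this forms its ylide F7, which adds to 12 to give the (1S,2R) anti betaine F8 and the (1R,2S) anti betaine F9, and these close to racemic trans bromide, that is 15 together with its (2R,3R) enantiomer F10. Preparative HPLC on a chiral stationary phase separates the two, the bromine allowing the absolute configuration to be assigned by anomalous dispersion, and the route is rejoined at 15.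

3. Step 11. What may go wrong is that the strong acid ionises the C2–O bond of the dihydrofuran or lets the benzylic cation alkylate a dimethoxyphenyl ring, or that the labile salt is lost on isolation. The fallback avoids acid and makes the C–S bond by halide abstraction. It sets out from 18: MsCl and i‑Pr2NEt in CH2Cl2 at −20 °C should give (2S,3S)-7-(chloromethyl)-2-(2,4-dimethoxyphenyl)-3-(3,5-dimethoxyphenyl)-4-methoxy-2,3-dihydro-1-benzofuran F11 by collapse of the mesylate with chloride. The crude chloride is treated at once with 3 and AgBF4 in CH2Cl2, silver chloride precipitates, and the route is rejoined at 19.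

**Further compounds**

F1 | step 16 | 1-{[(2S,3S)-2-(2,4-dimethoxyphenyl)-3-(3,5-dimethoxyphenyl)-4-methoxy-2,3-dihydro-1-benzofuran-7-yl]methyl}thiolan-1-ium tetrafluoroborate | C1CC[S+](C1)Cc1ccc(OC)c2c1O[C@H](c1ccc(OC)cc1OC)[C@H]2c1cc(OC)cc(OC)c1.F[B-](F)(F)F
F2 | step 16 | ylide of F1 | C1CC[S+](C1)[CH-]c1ccc(OC)c2c1O[C@H](c1ccc(OC)cc1OC)[C@H]2c1cc(OC)cc(OC)c1
F3 | step 16 | anti betaine with (1S,2R) ethyl centres, thiolanium analogue of 28 | C1CC[S+](C1)[C@@H](c1ccc(OC)c2c1O[C@H](c1ccc(OC)cc1OC)[C@H]2c1cc(OC)cc(OC)c1)[C@@H](c1cc(OC)cc(OC)c1)c1c(OC)cc(/C=C/c2ccc(OC)cc2)cc1[O-]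
F4 | step 16 | anti betaine with (1R,2S) ethyl centres | C1CC[S+](C1)[C@H](c1ccc(OC)c2c1O[C@H](c1ccc(OC)cc1OC)[C@H]2c1cc(OC)cc(OC)c1)[C@H](c1cc(OC)cc(OC)c1)c1c(OC)cc(/C=C/c2ccc(OC)cc2)cc1[O-]
F5 | step 16 | ring A (2R,3R) diastereomer of 29 | COc1ccc(/C=C/c2cc(OC)c3c(c2)O[C@@H](c2ccc(OC)c4c2O[C@H](c2ccc(OC)cc2OC)[C@H]4c2cc(OC)cc(OC)c2)[C@@H]3c2cc(OC)cc(OC)c2)cc1
F6 | step 8 | 1-(2,4-dimethoxybenzyl)thiolan-1-ium tetrafluoroborate | COc1ccc(C[S+]2CCCC2)c(OC)c1.F[B-](F)(F)F
F7 | step 8 | ylide of F6 | COc1ccc([CH-][S+]2CCCC2)c(OC)c1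
F8 | step 8 | (1S,2R) anti betaine, thiolanium analogue of 14 | C1CC[S+](C1)[C@@H](c1ccc(OC)cc1OC)[C@@H](c1cc(OC)cc(OC)c1)c1c(OC)ccc(Br)c1[O-]
F9 | step 8 | (1R,2S) anti betaine | C1CC[S+](C1)[C@H](c1ccc(OC)cc1OC)[C@H](c1cc(OC)cc(OC)c1)c1c(OC)ccc(Br)c1[O-]
F10 | step 8 | (2R,3R)-7-bromo-2-(2,4-dimethoxyphenyl)-3-(3,5-dimethoxyphenyl)-4-methoxy-2,3-dihydro-1-benzofuran | Brc1ccc(OC)c2c1O[C@@H](c1ccc(OC)cc1OC)[C@@H]2c1cc(OC)cc(OC)c1
F11 | step 11 | (2S,3S)-7-(chloromethyl)-2-(2,4-dimethoxyphenyl)-3-(3,5-dimethoxyphenyl)-4-methoxy-2,3-dihydro-1-benzofuran | ClCc1ccc(OC)c2c1O[C@H](c1ccc(OC)cc1OC)[C@H]2c1cc(OC)cc(OC)c1
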